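I decided to give you a floor for the amber run instead of a scaled curve: red, grey and blue each held 2.00 mM of free catalyst, so they show how the rate follows starting material but not how it follows catalyst.

| flask | starting material | free catalyst | time |
|---|---|---|---|
| red | 200 mM | 2.00 mM |  |
| grey | 100 mM | 2.00 mM |  |
| blue | 400 mM | 2.00 mM |  |
| amber | 400 mM | 0.660 mM | 28 h |

| run | time / h | [target] / mM |
|---|---|---|
| red run | 1.1 | 8.8 |
| red run | 2.5 | 20.8 |
| red run | 5.6 | 43.6 |
| red run | 13 | 94.1 |
| red run | 28 | 163.1 |
| grey run | 1.1 | 4.5 |
| grey run | 2.5 | 13.7 |
| grey run | 5.6 | 29.6 |
| grey run | 13 | 58.6 |
| grey run | 28 | 89.2 |
| blue run | 1.1 | 12.7 |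
| blue run | 2.5 | 30.2 |
| blue run | 5.6 | 64.0 |
| blue run | 13 | 140.2 |
| blue run | 28 | 263.8 |

(readings scatter by 1 mM)

- Overall: starting material -> target, with free catalyst as catalyst.
- Constant volume, constant temperature.
- Bound and free are read together.
- An order is taken over about fifteen percent of the charge, up and down.

- the power of [starting material] that the first rate follows, about the charge of the red run; measure it at two percent of starting material made into target (one fixed amount of target, the same in the runs compared)
- the grey run starts with 100 mM less of starting material than the red run, and with no target. Compared where both hold the same amount of starting material, once fifteen percent of what the grey run was charged with has turned into target, is the grey run faster, slower or alike (within a tenth)?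
- target in the amber run at 28 h, as a share of the starting material charged

Write S for the starting material and r for the rate of target formation. I solved the two ends and joined them. At the low end, the grey run between 13 h and 28 h gave 2.04 mM h⁻¹ at a mean S of 26.1 mM. At the high end, the blue run gave 11.4 mM h⁻¹ up to 5.6 h, at a mean S of 368 mM, and 8.24 mM h⁻¹ between 13 h and 28 h, at a mean S of 198 mM.

I passed r = V·S/(K+S) + k_f·S through these points, with V the plateau of the catalysed part and K its half-saturation constant. That gave 0.0116 h⁻¹ for k_f, the floor constant: the first-order constant of the part of the rate that doesn't level off, which I took as an uncatalysed background. It is a reading and carries the scatter of these points. With that part working by itself, the share of S made into target after time t is 1 − exp(−k_f·t), which over 28 h came to 27.8 %. That floor was my number for the amber run.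

The forecast gave an order of 0.5, called the grey run alike, and put the amber run at 25.8 %, saying “I assume the rate is first order in catalyst, though no run tests this”. We differed on the amber run, where my floor stood higher than its figure.

The flask gave an order of 0.53, alike for the grey run, and 31.8 % for the amber run, which stood 4 percentage points higher than my floor.

    free catalyst + starting material ⇌ catalyst-substrate complex, settled at all times (13.00 M⁻¹)
    catalyst-substrate complex → target + free catalyst (9.648 h⁻¹)
    starting material → target (0.01364 h⁻¹)
    free catalyst + impurity → spent catalyst

In the blue run, 0.810 mM of catalyst, free and bound together, outlasted the 1.19 mM of impurity, and the step through the catalyst-substrate complex ran beside the direct step, whose constant of 0.0136 h⁻¹ gives 5.40 mM h⁻¹ of the simulated 12 mM h⁻¹, a share of 45.3 %. In the amber run, the impurity exceeded the 0.660 mM of free catalyst and turned it at once into spent catalyst, and the direct step then ran for 28 h and took the amber run to 31.8 %.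

(All runs were computed for an exercise; scatter was added.)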